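**Plan**

- Retrosynthesis (oxolane numbered O1, C2H2, C3(OH)(benzyl), C4(CH2OH), C5(aryl)): the benzylic CH2–C3 bond is cut first, through a temporary δ-lactone C4–CH2–O–C(=O)–CH(aryl)–C3 whose carbonyl carbon is later lost as CO2. Then O1–C2 (carbenoid O–H insertion), C4–C5 (syn aldol), and in the dihydrobenzofuran C2–C3 (carbenoid C–H insertion).
- Forward: cis-dihydrobenzofuran ring, then its 5-carbaldehyde, syn aldol, diazoketone, oxolan-3-one ring, aryl(bromo)acetate tether on the C4 CH2OH, SmI2 Reformatsky closure onto C3=O, lactone opening with loss of CO2, deprotection.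
- Enabling feature: the CH2OH on C4 is next to the carbinol carbon C3 and cis to the benzyl group. An ester on that oxygen can reach the C3 carbonyl only on the face carrying the C4 and C5 substituents, the face an external benzyl nucleophile would avoid.
- Stereochemistry: benzofuran C2/C3 (cis) from the chiral Rh(II) carboxylate; oxolane C4/C5 (cis) from the (R)-4-benzyloxazolidinone boron aldol; C3 from the tether (cis-fused 6/5 bicycle).

Key step: step 19

Assumption: Rh2(S-PTTL)4 is taken to give the (2R,3S) ester 9; if its sense of induction is the opposite, Rh2(R-PTTL)4 is used under the same conditions.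

Abbreviations in names: BnV = 4-(benzyloxy)-3-methoxyphenyl; Ar = (2R,3R)-2-(BnV)-3-{[(tert-butyldiphenylsilyl)oxy]methyl}-7-methoxy-2,3-dihydro-1-benzofuran-5-yl (2,3-cis); TBS = tert-butyldimethylsilyl.

**Route**

Step 1
Reactants: 1 4-bromo-2-methoxyphenol
Product: 2 1-(allyloxy)-4-bromo-2-methoxybenzene
Conditions: allyl bromide, K2CO3, acetone, reflux
Reagents that add atoms: allyl bromide, C=CCBr
Why: Williamson O-allylation of the phenoxide sets up the Claisen rearrangement.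

Step 2
Reactants: 2 1-(allyloxy)-4-bromo-2-methoxybenzene
Product: 3 2-allyl-4-bromo-6-methoxyphenol
Conditions: N,N-diethylaniline, 200 °C
Reagents that add atoms: none
Why: The aromatic Claisen rearrangement should deliver the allyl group to the only free ortho carbon, since the other ortho position carries OMe and the para position carries Br.

Step 3
Reactants: 3 2-allyl-4-bromo-6-methoxyphenol; 4 [4-(benzyloxy)-3-methoxyphenyl]methanol
Product: 5 1-allyl-2-{[4-(benzyloxy)-3-methoxybenzyl]oxy}-5-bromo-3-methoxybenzene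
Conditions: PPh3, DIAD, THF, 0 °C to rt
Reagents that add atoms: none
Why: Mitsunobu etherification of an acidic phenol with a primary benzylic alcohol installs the CH2 that later becomes C2 of the dihydrobenzofuran.

Step 4
Reactants: 5 1-allyl-2-{[4-(benzyloxy)-3-methoxybenzyl]oxy}-5-bromo-3-methoxybenzene
Product: 6 (2-{[4-(benzyloxy)-3-methoxybenzyl]oxy}-5-bromo-3-methoxyphenyl)acetic acid
Conditions: KMnO4 (cat.), NaIO4, K2CO3 (to pH 8), t-BuOH/H2O, rt
Reagents that add atoms: sodium periodate, [Na+].[O-]I(=O)(=O)=O; water, O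
Why: Lemieux–von Rudloff cleavage of the terminal alkene should give the arylacetic acid under near-neutral conditions that spare the electron-rich rings and the benzylic ethers.

Step 5
Reactants: 6 (2-{[4-(benzyloxy)-3-methoxybenzyl]oxy}-5-bromo-3-methoxyphenyl)acetic acid
Product: 7 methyl (2-{[4-(benzyloxy)-3-methoxybenzyl]oxy}-5-bromo-3-methoxyphenyl)acetate
Conditions: MeI, K2CO3, DMF, rt
Reagents that add atoms: iodomethane, CI
Why: SN2 O-methylation of the carboxylate avoids acid, which the p-alkoxybenzyl aryl ether would not tolerate.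

Step 6
Reactants: 7 methyl (2-{[4-(benzyloxy)-3-methoxybenzyl]oxy}-5-bromo-3-methoxyphenyl)acetate
Product: 8 methyl 2-diazo-2-(2-{[4-(benzyloxy)-3-methoxybenzyl]oxy}-5-bromo-3-methoxyphenyl)acetate
Conditions: 4-acetamidobenzenesulfonyl azide, DBU, MeCN, 0 °C to rt
Reagents that add atoms: 4-acetamidobenzenesulfonyl azide, CC(=O)Nc1ccc(cc1)S(=O)(=O)N=[N+]=[N-]
Why: Regitz diazo transfer to the benzylic ester methylene gives the donor/acceptor diazo ester.

Step 7
Reactants: 8 methyl 2-diazo-2-(2-{[4-(benzyloxy)-3-methoxybenzyl]oxy}-5-bromo-3-methoxyphenyl)acetate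
Product: 9 methyl (2R,3S)-2-(BnV)-5-bromo-7-methoxy-2,3-dihydro-1-benzofuran-3-carboxylate (2,3-cis)
Conditions: Rh2(S-PTTL)4 (1 mol%), toluene, −60 °C
Reagents that add atoms: none
Why: Intramolecular Rh(II)-carbenoid 1,5 C–H insertion into the ether CH2 closes the dihydrofuran ring in a concerted step that should give the kinetic cis product, with the chiral carboxylate ligands fixing the absolute configuration of both C2 and C3.

Step 8
Reactants: 9 methyl (2R,3S)-2-(BnV)-5-bromo-7-methoxy-2,3-dihydro-1-benzofuran-3-carboxylate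
Product: 10 [(2R,3R)-2-(BnV)-5-bromo-7-methoxy-2,3-dihydro-1-benzofuran-3-yl]methanol (2,3-cis)
Conditions: DIBAL-H, CH2Cl2, −78 to −20 °C; Rochelle salt
Reagents that add atoms: none
Why: Non-basic hydride reduction of the ester at low temperature should leave the acidic C3–H, and therefore the cis relationship, untouched.

Step 9
Reactants: 10 [(2R,3R)-2-(BnV)-5-bromo-7-methoxy-2,3-dihydro-1-benzofuran-3-yl]methanol
Product: 11 {[(2R,3R)-2-(BnV)-5-bromo-7-methoxy-2,3-dihydro-1-benzofuran-3-yl]methoxy}(tert-butyl)diphenylsilane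
Conditions: TBDPSCl, imidazole, DMF, rt
Reagents that add atoms: tert-butyl(chloro)diphenylsilane, CC(C)(C)[Si](Cl)(c1ccccc1)c1ccccc1
Why: Silylation of the primary alcohol gives an ether that survives organolithium, boron triflate, peroxide, SmI2 and the later selective removal of a TBS group.

Step 10
Reactants: 11 {[(2R,3R)-2-(BnV)-5-bromo-7-methoxy-2,3-dihydro-1-benzofuran-3-yl]methoxy}(tert-butyl)diphenylsilane
Product: 13 (2R,3R)-2-(BnV)-3-{[(tert-butyldiphenylsilyl)oxy]methyl}-7-methoxy-2,3-dihydro-1-benzofuran-5-carbaldehyde (Ar–CHO), via aryllithium 12 (not isolated)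
Conditions: n-BuLi, THF, −78 °C; DMF, −78 to 0 °C; aq. NH4Cl
Reagents that add atoms: n-butyllithium, [Li]CCCC (lithium, retained only in 12); N,N-dimethylformamide, CN(C)C=O
Why: Bromine–lithium exchange followed by formylation with DMF places the aldehyde para to the ring oxygen without touching the two stereocentres.

Step 11
Reactants: 14 3-[(tert-butyldimethylsilyl)oxy]propanoic acid; 15 (R)-4-benzyl-1,3-oxazolidin-2-one
Product: 17 (R)-4-benzyl-3-{3-[(tert-butyldimethylsilyl)oxy]propanoyl}-1,3-oxazolidin-2-one, via mixed pivalic anhydride 16 (not isolated)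
Conditions: PivCl, Et3N, THF, −20 °C; then 15, LiCl, rt
Reagents that add atoms: pivaloyl chloride, CC(C)(C)C(Cl)=O (retained only in 16)
Why: N-acylation of the oxazolidinone through the mixed anhydride with LiCl activation avoids a strong base and an acid chloride.

Step 12
Reactants: 17 (R)-4-benzyl-3-{3-[(tert-butyldimethylsilyl)oxy]propanoyl}-1,3-oxazolidin-2-one; 13 Ar–CHO
Product: 19 (4R)-4-benzyl-3-[(2R,3R)-3-Ar-2-{[(TBS)oxy]methyl}-3-hydroxypropanoyl]-1,3-oxazolidin-2-one, via (Z)-dibutylboron enolate 18 (not isolated)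
Conditions: Bu2BOTf, i-Pr2NEt, CH2Cl2, −78 to 0 °C; 13, −78 to 0 °C; pH 7 buffer, MeOH, H2O2, 0 °C
Reagents that add atoms: dibutylboron triflate, CCCCB(CCCC)OS(=O)(=O)C(F)(F)F (boron and butyl groups, retained only in 18)
Why: The Evans syn aldol of the (Z)-boron enolate through a closed chair transition state should give the 2,3-syn adduct, with the (R)-benzyl auxiliary selecting the enolate face so that the two new centres become C4 (R) and C5 (R) of the oxolane, cis to each other.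

Step 13
Reactants: 19 aldol adduct
Product: 20 (2R,3R)-3-Ar-2-{[(TBS)oxy]methyl}-3-hydroxypropanoic acid
Conditions: LiOH, H2O2, THF/H2O, 0 °C; Na2SO3; cold 1 M HCl to pH 4
Reagents that add atoms: hydrogen peroxide (as LiOOH), OO
Why: Hydroperoxide attacks the exocyclic imide carbonyl selectively, releasing the acid without epimerisation or retro-aldol at 0 °C.

Step 14
Reactants: 20 (2R,3R)-3-Ar-2-{[(TBS)oxy]methyl}-3-hydroxypropanoic acid
Product: 22 (3R,4R)-4-Ar-1-diazo-4-hydroxy-3-{[(TBS)oxy]methyl}butan-2-one, via isobutyl carbonic anhydride 21 (not isolated)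
Conditions: i-BuOCOCl, N-methylmorpholine, THF, −20 °C; CH2N2, Et2O, −20 to 0 °C
Reagents that add atoms: isobutyl chloroformate, CC(C)COC(Cl)=O (retained only in 21); diazomethane, C=[N+]=[N-]
Why: Acylation of diazomethane by the mixed anhydride (first stage of an Arndt–Eistert sequence) should proceed at the carboxylate in preference to the hindered secondary hydroxyl at low temperature.

Step 15
Reactants: 22 (3R,4R)-4-Ar-1-diazo-4-hydroxy-3-{[(TBS)oxy]methyl}butan-2-one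
Product: 23 (4R,5R)-5-Ar-4-{[(TBS)oxy]methyl}oxolan-3-one (4,5-cis)
Conditions: Rh2(OAc)4 (1 mol%), CH2Cl2, rt, slow addition
Reagents that add atoms: none
Why: Intramolecular Rh(II)-carbenoid O–H insertion forms the O1–C2 bond and the five-membered ring under neutral conditions, so the base-labile centre C4 next to the new ketone keeps its configuration.

Step 16
Reactants: 23 (4R,5R)-5-Ar-4-{[(TBS)oxy]methyl}oxolan-3-one
Product: 24 (4R,5R)-5-Ar-4-(hydroxymethyl)oxolan-3-one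
Conditions: HF·pyridine, pyridine, THF, 0 °C
Reagents that add atoms: none
Why: Buffered HF cleaves the primary TBS ether much faster than the TBDPS ether and is not basic enough to enolise the ketone.

Step 17
Reactants: 25 [4-(benzyloxy)-3-methoxyphenyl]acetic acid
Product: 27 2-bromo-2-[4-(benzyloxy)-3-methoxyphenyl]acetic acid (racemic), via dilithium enediolate 26 (not isolated)
Conditions: LDA (2.2 equiv), THF, −78 to 0 °C; CBr4, −78 °C; 1 M HCl
Reagents that add atoms: lithium diisopropylamide, [Li+].CC(C)[N-]C(C)C (lithium, retained only in 26); tetrabromomethane, BrC(Br)(Br)Br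
Why: Electrophilic bromination of the acid enediolate is regiospecific for the α-carbon and avoids radical conditions that would attack the O-benzyl CH2.

Step 18
Reactants: 24 (4R,5R)-5-Ar-4-(hydroxymethyl)oxolan-3-one; 27 2-bromo-2-[4-(benzyloxy)-3-methoxyphenyl]acetic acid
Product: 28 [(2R,3R)-2-Ar-4-oxooxolan-3-yl]methyl 2-bromo-2-(BnV)acetate (both epimers at CHBr)
Conditions: DCC, CH2Cl2, 0 °C, no DMAP
Reagents that add atoms: none
Why: Carbodiimide esterification of the primary alcohol without a nucleophilic base attaches the tether while avoiding β-elimination of the acyloxy group and epimerisation at C4.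

Step 19
Reactants: 28 [(2R,3R)-2-Ar-4-oxooxolan-3-yl]methyl 2-bromo-2-(BnV)acetate
Product: 29 (3R,3aR,7aR)-3-Ar-7-(BnV)-7a-hydroxytetrahydro-1H-furo[3,4-c]pyran-6(4H)-one (cis ring fusion, both C7 epimers)
Conditions: SmI2 (2.5 equiv), THF, −78 °C, slow addition of 28 at high dilution; pH 7 buffer at −78 °C
Reagents that add atoms: none
Why: Two single-electron transfers from SmI2 to the benzylic C–Br bond give a samarium(III) ester enolate that is held to the ketone oxygen by the oxophilic metal and adds to C3=O through a chair-like six-membered transition state, which is an intramolecular SmI2 Reformatsky reaction of a β-(α-haloacyloxy) ketone to a β-hydroxy-δ-lactone. The closure is 6-exo-trig at the carbonyl (6-enolexo for the enolate) and gives a δ-lactone fused to the oxolane at C3–C4. The new carbinol centre C3 is controlled by the tether: the O–C(=O)–C chain starts at the CH2 on C4 and can span only the carbonyl face syn to that CH2, so the C–C bond forms cis to CH2O and the hydroxyl ends trans, whereas an external benzyl nucleophile would enter anti to the C4 and C5 substituents and give the C3 epimer. The α-aryl lactone carbon forms without control, which is harmless because it becomes CH2 in step 20. The step needs reduction of C–Br ahead of the α-alkoxy ketone and no enolisation at C4; a benzylic α-bromo ester is reduced far faster than a dialkyl ketone at −78 °C and the medium is non-basic, so the cis C4/C5 relationship and the acyloxy group β to the ketone should survive.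

Step 20
Reactants: 29 δ-lactone
Product: 31 (3S,4R,5R)-5-Ar-3-[4-(benzyloxy)-3-methoxybenzyl]-4-(hydroxymethyl)oxolan-3-ol, via lithium hydroxy-carboxylate 30 (not isolated)
Conditions: LiOH (1.1 equiv), THF/H2O, 0 °C; then [Ir(dF(CF3)ppy)2(dtbbpy)]PF6 (1 mol%), PhSH (20 mol%), MeCN/H2O, 450 nm LED, rt
Reagents that add atoms: lithium hydroxide, [Li+].[OH-] (retained only in 30)
Why: Saponification frees the C4 CH2OH and an arylacetate carboxylate, which photoredox hydrodecarboxylation (carboxylate oxidation, loss of CO2, hydrogen-atom transfer from the thiol to the benzylic radical) should convert to the benzyl CH2 without touching the adjacent quaternary centre C3.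

Step 21
Reactants: 31 (3S,4R,5R)-5-Ar-3-[4-(benzyloxy)-3-methoxybenzyl]-4-(hydroxymethyl)oxolan-3-ol
Product: 32 (3S,4R,5R)-3-[4-(benzyloxy)-3-methoxybenzyl]-5-[(2R,3R)-2-(BnV)-3-(hydroxymethyl)-7-methoxy-2,3-dihydro-1-benzofuran-5-yl]-4-(hydroxymethyl)oxolan-3-ol
Conditions: TBAF, THF, 0 °C to rt; aq. NH4Cl
Reagents that add atoms: none
Why: Fluoride cleaves the remaining silyl ether, and nothing in the molecule is base-sensitive at this stage.

Step 22
Reactants: 32 bis(benzyl ether)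
Product: 33 (3S,4R,5R)-3-(4-hydroxy-3-methoxybenzyl)-5-[(2R,3R)-2-(4-hydroxy-3-methoxyphenyl)-3-(hydroxymethyl)-7-methoxy-2,3-dihydro-1-benzofuran-5-yl]-4-(hydroxymethyl)oxolan-3-ol
Conditions: H2 (1 atm), 10% Pd/C, EtOAc/EtOH, rt, stopped when both benzyl ethers are gone
Reagents that add atoms: none
Why: Hydrogenolysis of the two aryl benzyl ethers is expected to be much faster than cleavage of the cyclic benzylic C–O bonds at C5 of the oxolane and C2 of the dihydrobenzofuran under neutral conditions.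

**Compound list**

1 | 4-bromo-2-methoxyphenol | COc1cc(Br)ccc1O | starting material
2 | 1-(allyloxy)-4-bromo-2-methoxybenzene | C=CCOc1ccc(Br)cc1OC | intermediate
3 | 2-allyl-4-bromo-6-methoxyphenol | C=CCc1cc(Br)cc(OC)c1O | intermediate
4 | [4-(benzyloxy)-3-methoxyphenyl]methanol | COc1cc(CO)ccc1OCc1ccccc1 | starting material
5 | 1-allyl-2-{[4-(benzyloxy)-3-methoxybenzyl]oxy}-5-bromo-3-methoxybenzene | C=CCc1cc(Br)cc(OC)c1OCc1ccc(OCc2ccccc2)c(OC)c1 | intermediate
6 | (2-{[4-(benzyloxy)-3-methoxybenzyl]oxy}-5-bromo-3-methoxyphenyl)acetic acid | OC(=O)Cc1cc(Br)cc(OC)c1OCc1ccc(OCc2ccccc2)c(OC)c1 | intermediate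
7 | methyl (2-{[4-(benzyloxy)-3-methoxybenzyl]oxy}-5-bromo-3-methoxyphenyl)acetate | COC(=O)Cc1cc(Br)cc(OC)c1OCc1ccc(OCc2ccccc2)c(OC)c1 | intermediate
8 | methyl 2-diazo-2-(2-{[4-(benzyloxy)-3-methoxybenzyl]oxy}-5-bromo-3-methoxyphenyl)acetate | COC(=O)C(=[N+]=[N-])c1cc(Br)cc(OC)c1OCc1ccc(OCc2ccccc2)c(OC)c1 | intermediate
9 | methyl (2R,3S)-2-(BnV)-5-bromo-7-methoxy-2,3-dihydro-1-benzofuran-3-carboxylate (cis) | Brc1cc(OC)c2c(c1)[C@H](C(=O)OC)[C@H](c1ccc(OCc3ccccc3)c(OC)c1)O2 | intermediate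
10 | [(2R,3R)-2-(BnV)-5-bromo-7-methoxy-2,3-dihydro-1-benzofuran-3-yl]methanol (cis) | Brc1cc(OC)c2c(c1)[C@H](CO)[C@H](c1ccc(OCc3ccccc3)c(OC)c1)O2 | intermediate
11 | tert-butyldiphenylsilyl ether of 10 (Ar–Br) | Brc1cc(OC)c2c(c1)[C@H](CO[Si](c1ccccc1)(c1ccccc1)C(C)(C)C)[C@H](c1ccc(OCc3ccccc3)c(OC)c1)O2 | intermediate
12 | 5-lithio derivative of 11 (Ar–Li) | [Li]c1cc(OC)c2c(c1)[C@H](CO[Si](c1ccccc1)(c1ccccc1)C(C)(C)C)[C@H](c1ccc(OCc3ccccc3)c(OC)c1)O2 | intermediate
13 | (2R,3R)-2-(BnV)-3-{[(tert-butyldiphenylsilyl)oxy]methyl}-7-methoxy-2,3-dihydro-1-benzofuran-5-carbaldehyde (Ar–CHO) | O=Cc1cc(OC)c2c(c1)[C@H](CO[Si](c1ccccc1)(c1ccccc1)C(C)(C)C)[C@H](c1ccc(OCc3ccccc3)c(OC)c1)O2 | intermediate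
14 | 3-[(tert-butyldimethylsilyl)oxy]propanoic acid | CC(C)(C)[Si](C)(C)OCCC(=O)O | starting material
15 | (R)-4-benzyl-1,3-oxazolidin-2-one | O=C1N[C@H](Cc2ccccc2)CO1 | starting material
16 | 3-[(tert-butyldimethylsilyl)oxy]propanoic pivalic anhydride | CC(C)(C)C(=O)OC(=O)CCO[Si](C)(C)C(C)(C)C | intermediate
17 | (R)-4-benzyl-3-{3-[(tert-butyldimethylsilyl)oxy]propanoyl}-1,3-oxazolidin-2-one | O=C1OC[C@@H](Cc2ccccc2)N1C(=O)CCO[Si](C)(C)C(C)(C)C | intermediate
18 | (Z)-dibutylboron enolate of 17 | CCCCB(CCCC)O/C(=C\CO[Si](C)(C)C(C)(C)C)N1C(=O)OC[C@H]1Cc1ccccc1 | intermediate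
19 | (4R)-4-benzyl-3-[(2R,3R)-3-Ar-2-{[(TBS)oxy]methyl}-3-hydroxypropanoyl]-1,3-oxazolidin-2-one | O=C1OC[C@@H](Cc2ccccc2)N1C(=O)[C@H](CO[Si](C)(C)C(C)(C)C)[C@@H](O)c1cc(OC)c2c(c1)[C@H](CO[Si](c1ccccc1)(c1ccccc1)C(C)(C)C)[C@H](c1ccc(OCc3ccccc3)c(OC)c1)O2 | intermediate
20 | (2R,3R)-3-Ar-2-{[(TBS)oxy]methyl}-3-hydroxypropanoic acid | OC(=O)[C@H](CO[Si](C)(C)C(C)(C)C)[C@@H](O)c1cc(OC)c2c(c1)[C@H](CO[Si](c1ccccc1)(c1ccccc1)C(C)(C)C)[C@H](c1ccc(OCc3ccccc3)c(OC)c1)O2 | intermediate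
21 | mixed anhydride of 20 with isobutyl hydrogen carbonate | CC(C)COC(=O)OC(=O)[C@H](CO[Si](C)(C)C(C)(C)C)[C@@H](O)c1cc(OC)c2c(c1)[C@H](CO[Si](c1ccccc1)(c1ccccc1)C(C)(C)C)[C@H](c1ccc(OCc3ccccc3)c(OC)c1)O2 | intermediate
22 | (3R,4R)-4-Ar-1-diazo-4-hydroxy-3-{[(TBS)oxy]methyl}butan-2-one | [N-]=[N+]=CC(=O)[C@H](CO[Si](C)(C)C(C)(C)C)[C@@H](O)c1cc(OC)c2c(c1)[C@H](CO[Si](c1ccccc1)(c1ccccc1)C(C)(C)C)[C@H](c1ccc(OCc3ccccc3)c(OC)c1)O2 | intermediate
23 | (4R,5R)-5-Ar-4-{[(TBS)oxy]methyl}oxolan-3-one (4,5-cis) | O=C1CO[C@@H](c2cc(OC)c3c(c2)[C@H](CO[Si](c2ccccc2)(c2ccccc2)C(C)(C)C)[C@H](c2ccc(OCc4ccccc4)c(OC)c2)O3)[C@H]1CO[Si](C)(C)C(C)(C)C | intermediate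
24 | (4R,5R)-5-Ar-4-(hydroxymethyl)oxolan-3-one | O=C1CO[C@@H](c2cc(OC)c3c(c2)[C@H](CO[Si](c2ccccc2)(c2ccccc2)C(C)(C)C)[C@H](c2ccc(OCc4ccccc4)c(OC)c2)O3)[C@H]1CO | intermediate
25 | [4-(benzyloxy)-3-methoxyphenyl]acetic acid | COc1cc(CC(=O)O)ccc1OCc1ccccc1 | starting material
26 | dilithium enediolate of 25 | [Li+].[Li+].[O-]C([O-])=Cc1ccc(OCc2ccccc2)c(OC)c1 | intermediate
27 | 2-bromo-2-[4-(benzyloxy)-3-methoxyphenyl]acetic acid (racemic) | COc1cc(C(Br)C(=O)O)ccc1OCc1ccccc1 | intermediate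
28 | [(2R,3R)-2-Ar-4-oxooxolan-3-yl]methyl 2-bromo-2-(BnV)acetate (both CHBr epimers) | O=C1CO[C@@H](c2cc(OC)c3c(c2)[C@H](CO[Si](c2ccccc2)(c2ccccc2)C(C)(C)C)[C@H](c2ccc(OCc4ccccc4)c(OC)c2)O3)[C@H]1COC(=O)C(Br)c1ccc(OCc2ccccc2)c(OC)c1 | intermediate
29 | (3R,3aR,7aR)-3-Ar-7-(BnV)-7a-hydroxytetrahydro-1H-furo[3,4-c]pyran-6(4H)-one (cis-fused, both C7 epimers) | O=C1OC[C@@H]2[C@H](c3cc(OC)c4c(c3)[C@H](CO[Si](c3ccccc3)(c3ccccc3)C(C)(C)C)[C@H](c3ccc(OCc5ccccc5)c(OC)c3)O4)OC[C@]2(O)C1c1ccc(OCc2ccccc2)c(OC)c1 | intermediate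
30 | lithium 2-(BnV)-2-[(3R,4R,5R)-5-Ar-3-hydroxy-4-(hydroxymethyl)oxolan-3-yl]acetate | [Li+].[O-]C(=O)C(c1ccc(OCc2ccccc2)c(OC)c1)[C@@]1(O)CO[C@@H](c2cc(OC)c3c(c2)[C@H](CO[Si](c2ccccc2)(c2ccccc2)C(C)(C)C)[C@H](c2ccc(OCc4ccccc4)c(OC)c2)O3)[C@H]1CO | intermediate
31 | (3S,4R,5R)-5-Ar-3-[4-(benzyloxy)-3-methoxybenzyl]-4-(hydroxymethyl)oxolan-3-ol | COc1cc(C[C@@]2(O)CO[C@@H](c3cc(OC)c4c(c3)[C@H](CO[Si](c3ccccc3)(c3ccccc3)C(C)(C)C)[C@H](c3ccc(OCc5ccccc5)c(OC)c3)O4)[C@H]2CO)ccc1OCc1ccccc1 | intermediate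
32 | (3S,4R,5R)-3-[4-(benzyloxy)-3-methoxybenzyl]-5-[(2R,3R)-2-(BnV)-3-(hydroxymethyl)-7-methoxy-2,3-dihydro-1-benzofuran-5-yl]-4-(hydroxymethyl)oxolan-3-ol | COc1cc(C[C@@]2(O)CO[C@@H](c3cc(OC)c4c(c3)[C@H](CO)[C@H](c3ccc(OCc5ccccc5)c(OC)c3)O4)[C@H]2CO)ccc1OCc1ccccc1 | intermediate
33 | (3S,4R,5R)-3-(4-hydroxy-3-methoxybenzyl)-5-[(2R,3R)-2-(4-hydroxy-3-methoxyphenyl)-3-(hydroxymethyl)-7-methoxy-2,3-dihydro-1-benzofuran-5-yl]-4-(hydroxymethyl)oxolan-3-ol | COc1cc(C[C@@]2(O)CO[C@@H](c3cc(OC)c4c(c3)[C@H](CO)[C@H](c3ccc(O)c(OC)c3)O4)[C@H]2CO)ccc1O | target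

**Step count and risks**

Total steps: 22. Longest linear sequence: 20 (steps 1–10, 12–16, 18–22).

Steps most likely to fail:

1. Step 19. SmI2 may reduce the α-alkoxy ketone (C–O scission next to the carbonyl) before the bromide, the samarium enolate may be protonated before it closes, or the aldolate may revert by retro-aldol on quenching. Fallback, from 23 back to 32: the same C–C bond is made at the sp2 stage and the carbinol centre is set afterwards by oxygen delivery. Alcohol 4 is converted with SOCl2 to 4-(benzyloxy)-3-methoxybenzyl chloride F1, and zinc insertion (Zn, LiCl, THF) gives [4-(benzyloxy)-3-methoxybenzyl]zinc chloride F2. Ketone 23 is deprotonated at C2 (KHMDS, THF, −78 °C) and trapped with PhNTf2 to give the enol triflate F3. Negishi coupling of F3 with F2 (Pd(PPh3)4, THF) gives the 4-benzyl-2,3-dihydrofuran F4. Dimethyldioxirane should epoxidise the enol ether on the face anti to the C4 and C5 substituents to give the epoxide F5. DIBAL-H opens F5 at the acetal carbon to give the silyl-protected tertiary alcohol F6, with OH trans to the CH2O group. TBAF then removes both silyl groups and the route is rejoined at 32.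

2. Step 20. The β-hydroxy lactone may fragment by retro-aldol during saponification, or the electron-rich benzylic radical may be oxidised to a cation and captured by a neighbouring hydroxyl. Fallback, from 29 back to 31: DIBAL-H (CH2Cl2, −78 °C) reduces the lactone to the lactol F7. Its open hydroxy-aldehyde form is decarbonylated with [Rh(cod)Cl]2/dppp (cat., diglyme, 160 °C; Tsuji–Wilkinson decarbonylation), which gives 31 directly.

3. Step 14. Activation of the unprotected β-hydroxy acid may lead to O-acylation or β-lactone formation instead of the diazoketone. Fallback, from 19 back to 23: transamidation of 19 (MeONHMe·HCl, AlMe3, CH2Cl2) gives the Weinreb amide F8. Chloromethyllithium (ICH2Cl, MeLi·LiBr, THF, −78 °C, excess to cover the free hydroxyl) converts F8 to the chloromethyl ketone F9. Ag2O (CH2Cl2, rt, dark) closes the ring by intramolecular Williamson etherification and the route is rejoined at 23.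

**Further compounds**

F1 | step 19 | 4-(benzyloxy)-3-methoxybenzyl chloride | COc1cc(CCl)ccc1OCc1ccccc1
F2 | step 19 | [4-(benzyloxy)-3-methoxybenzyl]zinc chloride | COc1cc(C[Zn]Cl)ccc1OCc1ccccc1
F3 | step 19 | (4R,5R)-5-Ar-4-{[(TBS)oxy]methyl}-4,5-dihydrofuran-3-yl trifluoromethanesulfonate | O=S(=O)(OC1=CO[C@@H](c2cc(OC)c3c(c2)[C@H](CO[Si](c2ccccc2)(c2ccccc2)C(C)(C)C)[C@H](c2ccc(OCc4ccccc4)c(OC)c2)O3)[C@H]1CO[Si](C)(C)C(C)(C)C)C(F)(F)F
F4 | step 19 | (2R,3R)-2-Ar-4-[4-(benzyloxy)-3-methoxybenzyl]-3-{[(TBS)oxy]methyl}-2,3-dihydrofuran | COc1cc(CC2=CO[C@@H](c3cc(OC)c4c(c3)[C@H](CO[Si](c3ccccc3)(c3ccccc3)C(C)(C)C)[C@H](c3ccc(OCc5ccccc5)c(OC)c3)O4)[C@H]2CO[Si](C)(C)C(C)(C)C)ccc1OCc1ccccc1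
F5 | step 19 | 4,5-epoxide of F4 (2,6-dioxabicyclo[3.1.0]hexane, epoxide oxygen trans to the CH2OSi and Ar groups) | COc1cc(C[C@@]23O[C@@H]2O[C@@H](c2cc(OC)c4c(c2)[C@H](CO[Si](c2ccccc2)(c2ccccc2)C(C)(C)C)[C@H](c2ccc(OCc5ccccc5)c(OC)c2)O4)[C@H]3CO[Si](C)(C)C(C)(C)C)ccc1OCc1ccccc1
F6 | step 19 | (3S,4R,5R)-5-Ar-3-[4-(benzyloxy)-3-methoxybenzyl]-4-{[(TBS)oxy]methyl}oxolan-3-ol | COc1cc(C[C@@]2(O)CO[C@@H](c3cc(OC)c4c(c3)[C@H](CO[Si](c3ccccc3)(c3ccccc3)C(C)(C)C)[C@H](c3ccc(OCc5ccccc5)c(OC)c3)O4)[C@H]2CO[Si](C)(C)C(C)(C)C)ccc1OCc1ccccc1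
F7 | step 20 | (3R,3aR,7aR)-3-Ar-7-(BnV)-hexahydro-1H-furo[3,4-c]pyran-6,7a-diol (lactol of 29) | OC1OC[C@@H]2[C@H](c3cc(OC)c4c(c3)[C@H](CO[Si](c3ccccc3)(c3ccccc3)C(C)(C)C)[C@H](c3ccc(OCc5ccccc5)c(OC)c3)O4)OC[C@]2(O)C1c1ccc(OCc2ccccc2)c(OC)c1
F8 | step 14 | (2R,3R)-3-Ar-2-{[(TBS)oxy]methyl}-3-hydroxy-N-methoxy-N-methylpropanamide | CON(C)C(=O)[C@H](CO[Si](C)(C)C(C)(C)C)[C@@H](O)c1cc(OC)c2c(c1)[C@H](CO[Si](c1ccccc1)(c1ccccc1)C(C)(C)C)[C@H](c1ccc(OCc3ccccc3)c(OC)c1)O2
F9 | step 14 | (3R,4R)-4-Ar-1-chloro-4-hydroxy-3-{[(TBS)oxy]methyl}butan-2-one | ClCC(=O)[C@H](CO[Si](C)(C)C(C)(C)C)[C@@H](O)c1cc(OC)c2c(c1)[C@H](CO[Si](c1ccccc1)(c1ccccc1)C(C)(C)C)[C@H](c1ccc(OCc3ccccc3)c(OC)c1)O2
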